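The target is the inverse-demand oxa-Diels–Alder adduct of isobutylidene syncarpic acid and (+)-β-pinene, the scarce antipode, which is therefore remodelled from camphor-derived (1S)-ketopinic acid. In a 1-hydroxynorbornyl endo-2-tosylate the CMe2 bridge is antiperiplanar to the leaving group, and a semipinacol 1,2-shift moves it from C1 to C2. In one operation the cyclopentane holding CMe2 grows into the six-membered pinane ring (future spiro carbon, two CH2, both bridgehead CH, CMe2), the other cyclopentane shrinks to the cyclobutane and the carbinol becomes the ketone of (−)-nopinone; bridgehead C4 of ketopinic acid fixes the absolute configuration. Methylenation and cycloaddition finish the route.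

Key step: step 4

Assumption: (1S)-(+)-ketopinic acid 1 and syncarpic acid 10 are taken as catalogue compounds; the target is read as having the ether oxygen on the face of the spiro carbon remote from the CMe2 bridge and the isopropyl group cis to pinane bridgehead C1 across the dihydropyran ring.

Step 1
Reactants: 1 (1S)-(+)-ketopinic acid
Product: 5 (1S,4R)-1-hydroxy-7,7-dimethylbicyclo[2.2.1]heptan-2-one, via ketopinoyl chloride 2 (not isolated), via Barton ester 3 (not isolated), via bridgehead hydroperoxide 4 (not isolated)
Conditions: (COCl)2, DMF (cat.), CH2Cl2, rt; then sodium 2-thioxopyridin-1(2H)-olate (C5H4NNaOS), DMAP (cat.), t-BuSH, O2, PhMe, hν, rt; then P(OEt)3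
Reagents that add atoms: dioxygen, O=O
Why: Barton decarboxylative hydroxylation, in which the thiohydroxamate ester 3 fragments under light to CO2 and the 1-norbornyl bridgehead radical, O2 traps it and t-BuSH then P(OEt)3 reduce the peroxyl stage to the carbinol; the radical cannot invert inside the bicycle, so C1 and C4 keep their configuration.

Step 2
Reactants: 5 (1S,4R)-1-hydroxy-7,7-dimethylbicyclo[2.2.1]heptan-2-one
Product: 6 (1S,2S,4R)-7,7-dimethylbicyclo[2.2.1]heptane-1,2-diol (2-endo hydroxyl)
Conditions: Li, NH3 (l), THF, −78 to −33 °C; then NH4Cl
Reagents that add atoms: none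
Why: Dissolving-metal reduction under thermodynamic control should protonate the ketyl to the more stable endo (borneol-type) carbinol, which avoids the syn methyl of the CMe2 bridge and sets C2 as S, whereas hydride reagents would attack from the endo face and give the exo alcohol; the bridgehead C–O bond lies near the nodal plane of the ketyl and should survive.

Step 3
Reactants: 6 (1S,2S,4R)-7,7-dimethylbicyclo[2.2.1]heptane-1,2-diol
Product: 7 (1S,2S,4R)-1-hydroxy-7,7-dimethylbicyclo[2.2.1]heptan-2-yl 4-methylbenzenesulfonate
Conditions: TsCl, pyridine, DMAP (cat.), 0 °C to rt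
Reagents that add atoms: p-toluenesulfonyl chloride, Cc1ccc(cc1)S(=O)(=O)Cl
Why: Alcohol tosylation should select the secondary carbinol over the tertiary bridgehead carbinol on steric grounds, and no stereocentre is touched because the C–O bond stays intact.

Step 4
Reactants: 7 (1S,2S,4R)-1-hydroxy-7,7-dimethylbicyclo[2.2.1]heptan-2-yl 4-methylbenzenesulfonate
Product: 8 (1S,5R)-6,6-dimethylbicyclo[3.1.1]heptan-2-one [(−)-nopinone]
Conditions: KOtBu, THF, −20 °C to rt
Reagents that add atoms: none
Why: Deprotonation of the bridgehead carbinol triggers a semipinacol rearrangement in which the C1–C7 bond to the CMe2 bridge, which models place nearly antiperiplanar (about 155°) to the endo C2–OTs bond, migrates to C2 with inversion while C1–O becomes the carbonyl. The closest known reactions are the base-mediated semipinacol rearrangement of vicinal hydroxy sulfonates, long used on bridgehead carbinols to turn bicyclo[2.2.2]octanes into bicyclo[3.2.1]octanones, and the participation of the gem-dimethyl bridge when endo-bornyl derivatives ionise. No ring is closed by cyclisation: the 1,2-shift inserts C2 into the cyclopentane C1–C6–C5–C4–C7, which becomes the six-membered ring C1–C2–C3–C4–C5–C6 of nopinone, and at the same time contracts the cyclopentane C1–C2–C3–C4–C7 to the cyclobutane. The new bridgehead stereocentre (C1 of 8) follows from the stereospecific backside shift and is in any case dictated by C4 of 7, since the bicycle can only close cis. The step needs migration of C7 and not of the ethano carbon C6 (which would give a camphenilone-type norbornanone); this is secured by the endo leaving group (C6 is gauche, about 50°), by non-ionising anionic conditions, and by a geometry that allows neither epoxide formation nor anti elimination. The strain gained on going from norbornane to pinane should be paid for by carbonyl formation and loss of sulfonate.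

Step 5
Reactants: 8 (−)-nopinone
Product: 9 (1R,5R)-6,6-dimethyl-2-methylidenebicyclo[3.1.1]heptane [(+)-β-pinene]
Conditions: Ph3PCH3Br, KOtBu, THF, rt to 50 °C
Reagents that add atoms: methyltriphenylphosphonium bromide, C[P+](c1ccccc1)(c1ccccc1)c1ccccc1.[Br-]
Why: Wittig methylenation with the non-stabilised ylide should succeed on this hindered ketone because only CH2 is delivered, and the α-stereocentre C1 is a bridgehead that cannot epimerise through the enolate.

Step 6
Reactants: 10 syncarpic acid; 11 isobutyraldehyde
Product: 13 2,2,4,4-tetramethyl-6-(2-methylpropylidene)cyclohexane-1,3,5-trione (isobutylidene syncarpic acid), via Mannich base 12 (not isolated)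
Conditions: piperidine, CH2Cl2, rt; then 1 M HCl
Reagents that add atoms: none
Why: Knoevenagel condensation run through the Mannich adduct 12, in which piperidine masks the very electrophilic enetrione as it forms so that a second molecule of 10 cannot add in Michael fashion, and acid then expels piperidinium to release 13; no stereocentre is involved.

Step 7
Reactants: 9 (+)-β-pinene; 13 isobutylidene syncarpic acid
Product: 14 (1S,2S,4'R,5R)-6,6,6',6',8',8'-hexamethyl-4'-(propan-2-yl)-3',4'-dihydrospiro[bicyclo[3.1.1]heptane-2,2'-chromene]-5',7'(6'H,8'H)-dione (target)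
Conditions: PhMe, 70 °C, sealed tube
Reagents that add atoms: none
Why: Inverse-electron-demand oxa-Diels–Alder reaction in which the 1-oxadiene of 13 adds to the exocyclic alkene of 9 with oxygen bonding to the more substituted C2 and the alkene CH2 to the alkylidene carbon; approach to the alkene face remote from the CMe2 bridge should set the spiro centre (S, oxygen anti to CMe2), while C4' depends only on the endo/exo orientation, so both C4' epimers are to be expected and the target (isopropyl cis to bridgehead C1) is separated by chromatography.

Compound list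
1 | (1S,4R)-7,7-dimethyl-2-oxobicyclo[2.2.1]heptane-1-carboxylic acid, (1S)-(+)-ketopinic acid | O=C1C[C@H]2CC[C@]1(C(=O)O)C2(C)C | starting material
2 | (1S,4R)-7,7-dimethyl-2-oxobicyclo[2.2.1]heptane-1-carbonyl chloride (ketopinoyl chloride) | O=C1C[C@H]2CC[C@]1(C(=O)Cl)C2(C)C | intermediate (not isolated)
3 | 2-thioxopyridin-1(2H)-yl (1S,4R)-7,7-dimethyl-2-oxobicyclo[2.2.1]heptane-1-carboxylate (Barton ester) | O=C1C[C@H]2CC[C@]1(C(=O)ON3C=CC=CC3=S)C2(C)C | intermediate (not isolated)
4 | (1S,4R)-1-hydroperoxy-7,7-dimethylbicyclo[2.2.1]heptan-2-one | O=C1C[C@H]2CC[C@]1(OO)C2(C)C | intermediate (not isolated)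
5 | (1S,4R)-1-hydroxy-7,7-dimethylbicyclo[2.2.1]heptan-2-one | O=C1C[C@H]2CC[C@]1(O)C2(C)C | intermediate
6 | (1S,2S,4R)-7,7-dimethylbicyclo[2.2.1]heptane-1,2-diol (2-endo hydroxyl) | O[C@H]1C[C@H]2CC[C@]1(O)C2(C)C | intermediate
7 | (1S,2S,4R)-1-hydroxy-7,7-dimethylbicyclo[2.2.1]heptan-2-yl 4-methylbenzenesulfonate (endo tosylate) | Cc1ccc(cc1)S(=O)(=O)O[C@H]1C[C@H]2CC[C@]1(O)C2(C)C | intermediate
8 | (1S,5R)-6,6-dimethylbicyclo[3.1.1]heptan-2-one, (−)-nopinone | CC1(C)[C@@H]2CCC(=O)[C@H]1C2 | intermediate
9 | (1R,5R)-6,6-dimethyl-2-methylidenebicyclo[3.1.1]heptane, (+)-β-pinene | CC1(C)[C@@H]2CCC(=C)[C@H]1C2 | intermediate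
10 | 2,2,4,4-tetramethylcyclohexane-1,3,5-trione, syncarpic acid | CC1(C)C(=O)CC(=O)C(C)(C)C1=O | starting material
11 | 2-methylpropanal, isobutyraldehyde | CC(C)C=O | starting material
12 | 3-hydroxy-4,4,6,6-tetramethyl-2-[2-methyl-1-(piperidin-1-yl)propyl]cyclohex-2-ene-1,5-dione (Mannich base, racemic) | CC(C)C(N1CCCCC1)C1=C(O)C(C)(C)C(=O)C(C)(C)C1=O | intermediate (not isolated)
13 | 2,2,4,4-tetramethyl-6-(2-methylpropylidene)cyclohexane-1,3,5-trione, isobutylidene syncarpic acid | CC(C)C=C1C(=O)C(C)(C)C(=O)C(C)(C)C1=O | intermediate
14 | (1S,2S,4'R,5R)-6,6,6',6',8',8'-hexamethyl-4'-(propan-2-yl)-3',4'-dihydrospiro[bicyclo[3.1.1]heptane-2,2'-chromene]-5',7'(6'H,8'H)-dione | CC(C)[C@H]1C[C@]2(CC[C@@H]3C[C@H]2C3(C)C)OC2=C1C(=O)C(C)(C)C(=O)C2(C)C | target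

Total step count: 7 (steps 1–5 and 7 in line, step 6 on the side branch).
Longest linear sequence: 6 steps (1 → 5 → 6 → 7 → 8 → 9 → 14).

Steps most likely to fail

Step 4 (key step). The shift of the CMe2 bridge builds strain, and it may be outrun by elimination, by O-to-O sulfonyl transfer, or by heterolysis of the C1–C7 bond with ring opening instead of migration. The fallback sets out from 5 and comes back at 8, replacing the sulfonate by an electrophile-triggered semipinacol. Condensation of 5 with 2,4,6-triisopropylbenzenesulfonyl hydrazide (MeOH, cat. HCl) gives the sulfonylhydrazone F1. A Shapiro reaction (n-BuLi in excess, THF/TMEDA, −78 to 0 °C, the carbinol carried as its lithium alkoxide) gives the bridgehead allylic alcohol 7,7-dimethylbicyclo[2.2.1]hept-2-en-1-ol F2. N-Bromosuccinimide (CH2Cl2, 0 °C) should place the bromonium ion on the endo face, since the syn methyl of the CMe2 bridge blocks the exo face to three-membered-ring electrophiles. The same bridge, anti to the endo C2–Br bond, should then migrate to give 7-bromonopinone F3. Bu3SnH with AIBN (PhH, 80 °C) removes the bromine and gives 8. This path also does without steps 2 and 3.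

Step 2. Stereocontrol at C2 may be incomplete, because protonation of the chelated ketyl/carbanion need not follow the borneol-type preference. The fallback sets out from 5 and comes back at 6, reaching the endo carbinol by equilibration instead of by kinetic reduction. NaBH4 (MeOH, 0 °C) should give cleanly the exo diol (1S,2R,4R)-7,7-dimethylbicyclo[2.2.1]heptane-1,2-diol F4. Redox epimerisation of the secondary carbinol with (C5Ph5)Ru(CO)2Cl and KOtBu (both catalytic, PhMe, rt to 60 °C) should then equilibrate exo and endo alcohols through the ruthenium hydride and the bound ketone. The endo diol 6 is separated and F4 returned to the equilibration.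

Step 7. Endo/exo selectivity of the cycloaddition may be poor, and the orientation that places the bulky bridgehead side of the alkene away from the diene leads to the C4' epimer. The fallback sets out from 9 and 13 and comes back at 14, using catalyst control instead of substrate control. Cu(OTf)2 with a bis(oxazoline) ligand (tBu-box, 10 mol %, CH2Cl2, −40 °C) should bind the 1,3-dicarbonyl unit of 13 at two points and shield one face of the alkylidene carbon. The configuration at C4' is then fixed by the ligand, while β-pinene keeps its own facial preference. The ligand enantiomer that delivers 4'R is chosen in a pilot run. This fallback makes no new compound (F0).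

Further compounds
F1 | step 4 | N'-[(1S,4R)-1-hydroxy-7,7-dimethylbicyclo[2.2.1]heptan-2-ylidene]-2,4,6-triisopropylbenzenesulfonohydrazide | CC(C)c1cc(C(C)C)c(S(=O)(=O)NN=C2C[C@H]3CC[C@]2(O)C3(C)C)c(C(C)C)c1
F2 | step 4 | 7,7-dimethylbicyclo[2.2.1]hept-2-en-1-ol (single enantiomer from 5) | C1=C[C@H]2CC[C@]1(O)C2(C)C
F3 | step 4 | 7-bromo-6,6-dimethylbicyclo[3.1.1]heptan-2-one (7-bromonopinone, bromine syn to the three-carbon bridge) | CC1(C)[C@@H]2CCC(=O)[C@H]1[C@H]2Br
F4 | step 2 | (1S,2R,4R)-7,7-dimethylbicyclo[2.2.1]heptane-1,2-diol (2-exo hydroxyl) | O[C@@H]1C[C@H]2CC[C@]1(O)C2(C)C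
F0 | step 7 | none | none
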